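**Retrosynthetic overview**
- The target is 1-(4-hydroxyphenyl)octadecan-5-one; its only ring, the para-substituted phenol ring, is bought intact, so no ring is formed.
- Key disconnection: the C5(=O)–C6 bond, giving an acyl donor (the Weinreb amide of 5-(4-hydroxyphenyl)pentanoic acid) and a tridecyl nucleophile (the Grignard reagent from 1-bromotridecane).
- The Weinreb amide comes from commercial 5-(4-hydroxyphenyl)pentanoic acid and N,O-dimethylhydroxylamine hydrochloride; the phenol is left unprotected and costs one extra equivalent of Grignard reagent.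

Assumption: the SMILES has no stereocentre and no stereogenic double bond, so the target is achiral and is made exactly as drawn.

**Step 1**
Reactants: 1 5-(4-hydroxyphenyl)pentanoic acid; 2 N,O-dimethylhydroxylamine hydrochloride
Product: 5 Weinreb amide 5-(4-hydroxyphenyl)-N-methoxy-N-methylpentanamide, via O-acylisourea 3 (not isolated), via HOBt active ester 4 (not isolated)
Conditions: EDC·HCl (1.3 equiv), HOBt (1.3 equiv), N-methylmorpholine (3 equiv), 2 (1.5 equiv), CH2Cl2/DMF 9:1, 0 °C to rt, 14 h
Reagents that add atoms: N,O-dimethylhydroxylamine hydrochloride (2), CNOC.Cl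
Why: Carbodiimide amide coupling to a Weinreb amide, in which the HOBt ester 4 acylates the amine much faster than the free phenol, so no protection is needed and no stereocentre is involved.

**Step 2**
Reactants: 5 5-(4-hydroxyphenyl)-N-methoxy-N-methylpentanamide; 6 1-bromotridecane
Product: 9 target ketone 1-(4-hydroxyphenyl)octadecan-5-one, via tridecylmagnesium bromide 7 (not isolated), via magnesium hemiaminal chelate 8 (not isolated)
Conditions: 6 (4.0 equiv), Mg turnings (4.4 equiv), iodine crystal, THF, 45 °C, 2 h; then add to 5 in THF (3.5 equiv of titrated 7), 0 °C to rt, 3 h; 1 M aq. HCl, 0 °C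
Reagents that add atoms: 1-bromotridecane (6), CCCCCCCCCCCCCBr
Why: Weinreb ketone synthesis by Grignard addition, in which the first equivalent of 7 only deprotonates the phenol and the next adds once to give the stable five-membered magnesium chelate 8 (a transient racemic centre), which cannot over-add and collapses to the achiral ketone on acidic work-up.

**Compound list**
1 | 5-(4-hydroxyphenyl)pentanoic acid | OC(=O)CCCCc1ccc(O)cc1 | starting material
2 | N,O-dimethylhydroxylamine hydrochloride | CNOC.Cl | starting material
3 | O-acylisourea from 1 and EDC, N-ethyl-N'-[3-(dimethylamino)propyl]-O-[5-(4-hydroxyphenyl)pentanoyl]isourea | CCN=C(NCCCN(C)C)OC(=O)CCCCc1ccc(O)cc1 | intermediate (not isolated)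
4 | 1H-benzotriazol-1-yl 5-(4-hydroxyphenyl)pentanoate | O=C(CCCCc1ccc(O)cc1)On1nnc2ccccc12 | intermediate (not isolated)
5 | 5-(4-hydroxyphenyl)-N-methoxy-N-methylpentanamide | CON(C)C(=O)CCCCc1ccc(O)cc1 | intermediate
6 | 1-bromotridecane | CCCCCCCCCCCCCBr | starting material
7 | tridecylmagnesium bromide | CCCCCCCCCCCCC[Mg]Br | intermediate (not isolated)
8 | bis(bromomagnesium) salt of the tetrahedral adduct, 5-(N-methoxy-N-methylamino)-1-(4-oxidophenyl)octadecan-5-olate, racemic at C5 | CCCCCCCCCCCCCC(O[Mg]Br)(N(C)OC)CCCCc1ccc(O[Mg]Br)cc1 | intermediate (not isolated)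
9 | 1-(4-hydroxyphenyl)octadecan-5-one | CCCCCCCCCCCCCC(=O)CCCCc1ccc(O)cc1 | target

**Total step count:** 2
**Longest linear sequence:** 2

**Steps most likely to fail**
The route has only two steps, so both are ranked and there is no third step to name.

Step 2 is the riskier one. The bromomagnesium phenoxide of 5 may precipitate from THF and stall the addition. The fallback masks the phenol instead of carrying it as a salt. It sets out from 5: silylation (TBSCl, imidazole, DMF, rt) gives 5-[4-(tert-butyldimethylsilyloxy)phenyl]-N-methoxy-N-methylpentanamide F1. This stays in solution and needs only 1.3 equiv of tridecylmagnesium bromide 7 (THF, 0 °C), reacting through the magnesium chelate of the TBS-protected adduct F2, not isolated. Cold 1 M aq. HCl then releases 1-[4-(tert-butyldimethylsilyloxy)phenyl]octadecan-5-one F3. Desilylation with TBAF buffered by AcOH (THF, 0 °C) brings the fallback back to the route at 9.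

Step 1 is the second risk. Carbodiimide activation of an acid that also carries a free phenol can give phenolic ester oligomers and a poor yield of 5. The fallback avoids any activated acyl species. It sets out from 1: Fischer esterification (MeOH, catalytic H2SO4, reflux) gives methyl 5-(4-hydroxyphenyl)pentanoate F4. Separately, 2 and i-PrMgCl (THF, −20 °C) give chloromagnesium N-methoxy-N-methylamide F5, not isolated; one further equivalent of i-PrMgCl converts the phenol of F4 into its magnesium salt. F5 then converts the ester directly into the Weinreb amide (−20 to 0 °C, then aq. NH4Cl), and the fallback comes back to the route at 5.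

**Further compounds**
F1 | step 2 | 5-[4-(tert-butyldimethylsilyloxy)phenyl]-N-methoxy-N-methylpentanamide | CON(C)C(=O)CCCCc1ccc(O[Si](C)(C)C(C)(C)C)cc1
F2 | step 2 | bromomagnesium 1-[4-(tert-butyldimethylsilyloxy)phenyl]-5-(N-methoxy-N-methylamino)octadecan-5-olate | CCCCCCCCCCCCCC(O[Mg]Br)(N(C)OC)CCCCc1ccc(O[Si](C)(C)C(C)(C)C)cc1
F3 | step 2 | 1-[4-(tert-butyldimethylsilyloxy)phenyl]octadecan-5-one | CCCCCCCCCCCCCC(=O)CCCCc1ccc(O[Si](C)(C)C(C)(C)C)cc1
F4 | step 1 | methyl 5-(4-hydroxyphenyl)pentanoate | COC(=O)CCCCc1ccc(O)cc1
F5 | step 1 | chloromagnesium N-methoxy-N-methylamide | CON(C)[Mg]Cl
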